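The route rests on opening the benzene ring across C1–C6 and C2–C3 (C1: hydroxyl carbon between methoxy and side chain; C2: side-chain carbon; C4: second hydroxyl; C6: methoxy). The meta oxygens on C4 and C6, with unsubstituted C3 and C5, are the imprint of a 1,1-dimethoxy-3-silyloxybutadiene. C1 and C2 are the carbons of an alkyne carrying the side chain and an acetyl group. One cycloaddition–aromatisation builds the whole arene, with OH and OMe already differentiated and the acetyl group para to the free phenol, ready for Dakin oxidation. The dienophile is a TBS-protected (R)-hydroxy ynone derived from (R)-epichlorohydrin.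

Key step: step 7

Remark on the chemistry: the target stereocentre is (R) (O > CH2Ar > undecyl); it is taken from the chiral pool and no bond to it is made or broken in any step, and the ranking of its substituents stays the same, so every intermediate is (R). From step 8 on, all operations are assumed to run under argon in degassed solvents, because methoxyhydroquinones oxidise easily.

Step 1
Reactants: 1 (R)-epichlorohydrin; 2 decylmagnesium bromide
Product: 3 (R)-1-chlorotridecan-2-ol
Conditions: 2 (1.2 equiv), CuI (10 mol %), THF, −40 → 0 °C; then cold 1 M HCl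
Reagents that add atoms: none
Why: Copper-catalysed Grignard opening of the epoxide is an SN2 attack at the unsubstituted ring carbon, faster than displacement of chloride, so the C–O bond at the stereocentre stays intact and the configuration of 1 is carried into 3.

Step 2
Reactants: 3 (R)-1-chlorotridecan-2-ol; 4 lithium acetylide ethylenediamine complex
Product: 6 (R)-pentadec-1-yn-4-ol, via (R)-2-undecyloxirane 5 (not isolated)
Conditions: 4 (3 equiv), DMSO, 0 °C → rt; then H2O
Reagents that add atoms: none
Why: The lithium alkoxide closes to the terminal epoxide (intramolecular Williamson reaction) and a second equivalent of acetylide opens it by SN2 attack at the CH2 carbon (acetylide opening of an epoxide), neither event touching the carbinol centre.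

Step 3
Reactants: 6 (R)-pentadec-1-yn-4-ol
Product: 7 (R)-tert-butyldimethyl(pentadec-1-yn-4-yloxy)silane
Conditions: TBSCl, imidazole, DMF, rt
Reagents that add atoms: tert-butyldimethylsilyl chloride, CC(C)(C)[Si](C)(C)Cl
Why: Imidazole-promoted silylation of a secondary alcohol gives a TBS ether that tolerates the organolithium, thermal and alkaline peroxide steps ahead and later keeps the hydroxyl from forming a cyclic hemiketal with the aryl ketone.

Step 4
Reactants: 7 (R)-tert-butyldimethyl(pentadec-1-yn-4-yloxy)silane; 8 N-methoxy-N-methylacetamide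
Product: 10 (R)-6-(tert-butyldimethylsilyloxy)heptadec-3-yn-2-one, via lithium alkynide 9 (not isolated)
Conditions: n-BuLi (1.05 equiv), THF, −78 °C; then 8 (1.3 equiv), −78 → 0 °C; then poured into cold 1 M HCl
Reagents that add atoms: none
Why: Weinreb ketone synthesis, in which the lithium alkynide adds once to the N-methoxy-N-methylamide and the chelated adduct collapses to the methyl ynone only on acidic quench, which also protonates the released amine so that it cannot add to the ynone.

Step 5
Reactants: 11 1,1-dimethoxyethene; 12 acetyl chloride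
Product: 13 4,4-dimethoxybut-3-en-2-one
Conditions: Et3N (1.1 equiv), Et2O, 0 °C → rt
Reagents that add atoms: none
Why: C-Acylation of an electron-rich ketene acetal by an acid chloride at its nucleophilic CH2 carbon, with the amine taking up HCl, should give the β,β-dimethoxy enone.

Step 6
Reactants: 13 4,4-dimethoxybut-3-en-2-one
Product: 15 1,1-dimethoxy-3-(trimethylsilyloxy)buta-1,3-diene, via lithium dienolate 14 (not isolated)
Conditions: LiN(CHMe2)2 (commercial solution, 1.1 equiv), THF, −78 °C; then TMSCl, −78 °C → rt; pentane, filtration, distillation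
Reagents that add atoms: chlorotrimethylsilane, C[Si](C)(C)Cl
Why: Kinetic deprotonation of the methyl group, the only enolisable position, and O-silylation of the cross-conjugated enolate (silyl enol ether formation) should give the 2-silyloxy diene.

Step 7
Reactants: 10 (R)-6-(tert-butyldimethylsilyloxy)heptadec-3-yn-2-one; 15 1,1-dimethoxy-3-(trimethylsilyloxy)buta-1,3-diene
Product: 18 1-{4-hydroxy-2-methoxy-6-[(R)-2-(tert-butyldimethylsilyloxy)tridecyl]phenyl}ethan-1-one, via cyclohexa-1,4-diene cycloadduct 16 (not isolated), via aryl trimethylsilyl ether 17 (not isolated)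
Conditions: 15 (3 equiv), toluene, 100 °C, sealed tube, Ar; then PPTS (cat.), MeOH, rt
Reagents that add atoms: none
Why: A normal-electron-demand Diels–Alder reaction in which the diene CH2 terminus (future C3, made the most nucleophilic carbon by both the silyloxy group and the ketene acetal) bonds to the β-carbon of the ynone (C2) and the acetal carbon (C6) bonds to the acetyl-bearing α-carbon (C1), giving cycloadduct 16. The closest known reaction type is the benzannulation of 1,1-dialkoxy-3-silyloxybutadienes with acetylenic ketones and esters, which aromatise by loss of alcohol; β-alkyl ynones are slower than terminal ones, hence the heating and the excess of diene. The benzene ring is closed by an intermolecular [4+2] cycloaddition that forms both ring bonds, after which 1,4-elimination of methanol (H from C3, OMe from C6) gives aryl silyl ether 17 and methanolysis of its labile aryl O–Si bond frees the C4 phenol. No stereocentre is created; the existing carbinol centre is two atoms from the alkyne, no bond to it changes, and its secondary TBS ether is stable to heat and to PPTS in methanol. The step needs regioselectivity (acetyl next to OMe, chain next to a ring CH), secured by the matched polarisation of diene and ynone, and chemoselectivity for C≡C over C=O, secured by running it thermally without Lewis acid.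

Step 8
Reactants: 18 1-{4-hydroxy-2-methoxy-6-[(R)-2-(tert-butyldimethylsilyloxy)tridecyl]phenyl}ethan-1-one
Product: 20 2-methoxy-6-[(R)-2-(tert-butyldimethylsilyloxy)tridecyl]benzene-1,4-diol, via aryl acetate 19 (not isolated)
Conditions: 30% aq H2O2 (4 equiv), NaOH (3 equiv), THF–H2O, 0 °C → rt, Ar; then aq Na2S2O4, 1 M HCl to pH 5
Reagents that add atoms: hydrogen peroxide, OO
Why: Dakin oxidation, in which hydroperoxide adds to the ketone, the electron-rich aryl group (para phenoxide, ortho methoxy) migrates to oxygen in preference to methyl (Baeyer–Villiger-type shift) and the aryl acetate is saponified in the same flask, the TBS ether being inert to aqueous alkali.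

Step 9
Reactants: 20 2-methoxy-6-[(R)-2-(tert-butyldimethylsilyloxy)tridecyl]benzene-1,4-diol
Product: 22 (R)-1-(2,5-diacetoxy-3-methoxyphenyl)tridecan-2-yl acetate, via triol 21 (not isolated)
Conditions: 1.25 M HCl in MeOH, rt, Ar; evaporation; then Ac2O, pyridine, DMAP (cat.), CH2Cl2, rt
Reagents that add atoms: acetic anhydride, CC(=O)OC(C)=O
Why: Acid-catalysed methanolysis of the silyl ether keeps the hydroquinone away from base and air, and the crude triol is then fully O-acetylated under DMAP catalysis, so the oxidation-prone intermediate is never isolated.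

Step 10
Reactants: 22 (R)-1-(2,5-diacetoxy-3-methoxyphenyl)tridecan-2-yl acetate
Product: 23 (R)-1-(2,5-dihydroxy-3-methoxyphenyl)tridecan-2-yl acetate
Conditions: N2H4·H2O (2.5 equiv), THF–MeOH, 0 °C → rt, Ar; then aq NaH2PO4
Reagents that add atoms: none
Why: Chemoselective hydrazinolysis, in which aryl acetates with their phenoxide leaving groups are aminolysed far faster than the secondary alkyl acetate, while the reducing medium protects the hydroquinone from oxidation to the quinone.

Compound list
1 | (R)-epichlorohydrin, (R)-2-(chloromethyl)oxirane | ClC[C@H]1CO1 | starting material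
2 | decylmagnesium bromide | CCCCCCCCCC[Mg]Br | starting material
3 | (R)-1-chlorotridecan-2-ol | CCCCCCCCCCC[C@@H](O)CCl | intermediate
4 | lithium acetylide ethylenediamine complex | [Li+].[C-]#C.NCCN | starting material
5 | (R)-2-undecyloxirane | CCCCCCCCCCC[C@@H]1CO1 | intermediate
6 | (R)-pentadec-1-yn-4-ol | CCCCCCCCCCC[C@@H](O)CC#C | intermediate
7 | (R)-tert-butyldimethyl(pentadec-1-yn-4-yloxy)silane | CCCCCCCCCCC[C@@H](O[Si](C)(C)C(C)(C)C)CC#C | intermediate
8 | N-methoxy-N-methylacetamide | CC(=O)N(C)OC | starting material
9 | lithium alkynide of 7, lithium (R)-4-(tert-butyldimethylsilyloxy)pentadec-1-yn-1-ide | [Li+].[C-]#CC[C@@H](CCCCCCCCCCC)O[Si](C)(C)C(C)(C)C | intermediate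
10 | (R)-6-(tert-butyldimethylsilyloxy)heptadec-3-yn-2-one | CC(=O)C#CC[C@@H](CCCCCCCCCCC)O[Si](C)(C)C(C)(C)C | intermediate
11 | 1,1-dimethoxyethene | C=C(OC)OC | starting material
12 | acetyl chloride | CC(=O)Cl | starting material
13 | 4,4-dimethoxybut-3-en-2-one | CC(=O)C=C(OC)OC | intermediate
14 | lithium 4,4-dimethoxybuta-1,3-dien-2-olate | [Li+].[O-]C(=C)C=C(OC)OC | intermediate
15 | 1,1-dimethoxy-3-(trimethylsilyloxy)buta-1,3-diene | COC(OC)=CC(=C)O[Si](C)(C)C | intermediate
16 | 1-{6,6-dimethoxy-2-[(R)-2-(tert-butyldimethylsilyloxy)tridecyl]-4-(trimethylsilyloxy)cyclohexa-1,4-dien-1-yl}ethan-1-one | CC(=O)C1=C(C[C@@H](CCCCCCCCCCC)O[Si](C)(C)C(C)(C)C)CC(O[Si](C)(C)C)=CC1(OC)OC | intermediate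
17 | 1-{2-methoxy-6-[(R)-2-(tert-butyldimethylsilyloxy)tridecyl]-4-(trimethylsilyloxy)phenyl}ethan-1-one | CC(=O)c1c(OC)cc(O[Si](C)(C)C)cc1C[C@@H](CCCCCCCCCCC)O[Si](C)(C)C(C)(C)C | intermediate
18 | 1-{4-hydroxy-2-methoxy-6-[(R)-2-(tert-butyldimethylsilyloxy)tridecyl]phenyl}ethan-1-one | CC(=O)c1c(OC)cc(O)cc1C[C@@H](CCCCCCCCCCC)O[Si](C)(C)C(C)(C)C | intermediate
19 | 4-hydroxy-2-methoxy-6-[(R)-2-(tert-butyldimethylsilyloxy)tridecyl]phenyl acetate | CC(=O)Oc1c(OC)cc(O)cc1C[C@@H](CCCCCCCCCCC)O[Si](C)(C)C(C)(C)C | intermediate
20 | 2-methoxy-6-[(R)-2-(tert-butyldimethylsilyloxy)tridecyl]benzene-1,4-diol | Oc1c(OC)cc(O)cc1C[C@@H](CCCCCCCCCCC)O[Si](C)(C)C(C)(C)C | intermediate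
21 | 2-[(R)-2-hydroxytridecyl]-6-methoxybenzene-1,4-diol | Oc1c(OC)cc(O)cc1C[C@@H](CCCCCCCCCCC)O | intermediate
22 | (R)-1-(2,5-diacetoxy-3-methoxyphenyl)tridecan-2-yl acetate | CC(=O)Oc1c(OC)cc(OC(C)=O)cc1C[C@@H](CCCCCCCCCCC)OC(C)=O | intermediate
23 | (R)-1-(2,5-dihydroxy-3-methoxyphenyl)tridecan-2-yl acetate | CCCCCCCCCCC[C@H](Cc1cc(O)cc(OC)c1O)OC(C)=O | target

Total step count: 10. Longest linear sequence: 8 steps (steps 1, 2, 3, 4, 7, 8, 9, 10); steps 5 and 6 form the two-step diene branch.

Steps most likely to fail

Step 7. The cycloaddition of the β-alkyl ynone may be slow enough that the diene decomposes or transfers its silyl group on heating, or the regiocontrol may be incomplete. The fallback gives up the ring construction and starts from a preformed arene.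
- It sets out from 3, which NaOH in Et2O–H2O would close to the isolated epoxide 5.
- Commercial 3,5-dimethoxyphenylmagnesium bromide with CuI (cat.) in THF should open 5 at the CH2 carbon to give (R)-1-(3,5-dimethoxyphenyl)tridecan-2-ol F1.
- NaSEt in DMF at 140 °C should remove one of the two equivalent methyl groups to give 3-[(R)-2-hydroxytridecyl]-5-methoxyphenol F2.
- (KSO3)2NO in buffered aqueous acetone should oxidise the phenol at its free para position to 2-[(R)-2-hydroxytridecyl]-6-methoxycyclohexa-2,5-diene-1,4-dione F3.
- Ac2O and pyridine in CH2Cl2 at 0 °C should give (R)-1-(5-methoxy-3,6-dioxocyclohexa-1,4-dien-1-yl)tridecan-2-yl acetate F4.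
- Reduction with aqueous Na2S2O4 in EtOAc returns to the route at 23.

Step 8. Hydroperoxide may add only sluggishly to the doubly ortho-substituted carbonyl, and the hydroquinone may be over-oxidised in alkaline peroxide. The fallback uses a peracid on the protected phenol.
- It sets out from 18, which Ac2O and pyridine should convert into 4-acetyl-3-methoxy-5-[(R)-2-(tert-butyldimethylsilyloxy)tridecyl]phenyl acetate F5.
- Baeyer–Villiger oxidation with mCPBA and NaHCO3 in CH2Cl2 should give 2-methoxy-6-[(R)-2-(tert-butyldimethylsilyloxy)tridecyl]-1,4-phenylene diacetate F6.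
- F6 is then treated exactly as in step 9: HCl in MeOH removes the silyl group and transesterifies the aryl acetates to triol 21, and peracetylation in the same flask returns to the route at 22.

Step 10. The side-chain ester may be partly cleaved, or the electron-rich hydroquinone may oxidise in air during the amine treatment and work-up. The fallback replaces the aryl acetates by benzyl ethers that are removed under neutral reducing conditions.
- It sets out from 20, which BnBr and K2CO3 in DMF should convert into 1,4-bis(benzyloxy)-2-methoxy-6-[(R)-2-(tert-butyldimethylsilyloxy)tridecyl]benzene F7.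
- HCl in MeOH should give (R)-1-[2,5-bis(benzyloxy)-3-methoxyphenyl]tridecan-2-ol F8.
- Ac2O, pyridine and DMAP should give (R)-1-[2,5-bis(benzyloxy)-3-methoxyphenyl]tridecan-2-yl acetate F9.
- Hydrogenolysis (H2, 10% Pd/C, EtOAc) returns to the route at 23.

Further compounds
F1 | step 7 | (R)-1-(3,5-dimethoxyphenyl)tridecan-2-ol | CCCCCCCCCCC[C@@H](O)Cc1cc(OC)cc(OC)c1
F2 | step 7 | 3-[(R)-2-hydroxytridecyl]-5-methoxyphenol | CCCCCCCCCCC[C@@H](O)Cc1cc(O)cc(OC)c1
F3 | step 7 | 2-[(R)-2-hydroxytridecyl]-6-methoxycyclohexa-2,5-diene-1,4-dione | CCCCCCCCCCC[C@@H](O)CC1=CC(=O)C=C(OC)C1=O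
F4 | step 7 | (R)-1-(5-methoxy-3,6-dioxocyclohexa-1,4-dien-1-yl)tridecan-2-yl acetate | CCCCCCCCCCC[C@H](CC1=CC(=O)C=C(OC)C1=O)OC(C)=O
F5 | step 8 | 4-acetyl-3-methoxy-5-[(R)-2-(tert-butyldimethylsilyloxy)tridecyl]phenyl acetate | CC(=O)Oc1cc(OC)c(C(C)=O)c(C[C@@H](CCCCCCCCCCC)O[Si](C)(C)C(C)(C)C)c1
F6 | step 8 | 2-methoxy-6-[(R)-2-(tert-butyldimethylsilyloxy)tridecyl]-1,4-phenylene diacetate | CC(=O)Oc1cc(OC)c(OC(C)=O)c(C[C@@H](CCCCCCCCCCC)O[Si](C)(C)C(C)(C)C)c1
F7 | step 10 | 1,4-bis(benzyloxy)-2-methoxy-6-[(R)-2-(tert-butyldimethylsilyloxy)tridecyl]benzene | COc1cc(OCc2ccccc2)cc(C[C@@H](CCCCCCCCCCC)O[Si](C)(C)C(C)(C)C)c1OCc1ccccc1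
F8 | step 10 | (R)-1-[2,5-bis(benzyloxy)-3-methoxyphenyl]tridecan-2-ol | COc1cc(OCc2ccccc2)cc(C[C@@H](CCCCCCCCCCC)O)c1OCc1ccccc1
F9 | step 10 | (R)-1-[2,5-bis(benzyloxy)-3-methoxyphenyl]tridecan-2-yl acetate | COc1cc(OCc2ccccc2)cc(C[C@@H](CCCCCCCCCCC)OC(C)=O)c1OCc1ccccc1
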